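Cuts: the ring A bonds C3–Br and C6–Br go first, together with the aromaticity of ring A, leading back to 2-(2,4-dibromophenoxy)cyclohex-2-enone. Next comes the C2–O bond of the diaryl ether, back to 2,3-epoxycyclohexanone and 2,4-dibromophenol, and last the epoxide oxygen, back to cyclohex-2-enone.
Enabling feature: in ring A (C1 OH, C2 OAr) the bromines sit at C3 and C6, on either side of the two oxygen-bearing carbons, while C4 (para to OH) and C5 are free. At the cyclohexenone level C6 is the only α-CH2 of the C1 carbonyl and C3 is the β-carbon of the C2=C3 aryl enol ether, so both sites answer to carbonyl and enol ether polarity rather than to phenol directing effects.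
Forward order: no ring is built. Ring B is bought with its two bromines and ring A as a carbocycle, the two are joined at sp3 C2 by epoxide opening, and ring A then takes up three Br2 and is aromatized last.
Control: C6 is brominated twice through the kinetic lithium enolate and C3 through Br2 addition to the enol ether. One C6 bromine is sacrificed as HBr to reach the phenol oxidation level.
Stereochemistry: the target has no stereocentre; the sp3 centres that appear on the way are racemic and all vanish.

Key step: step 3

Remark on the chemistry: the ring A locants of the target (C1 oxygen-bearing, C2 aryloxy-bearing, then C3 to C6) are kept for every six-membered precursor. Racemic compounds are drawn as one enantiomer where relative configuration matters.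

Step 1
Reactants: 1 cyclohex-2-en-1-one
Product: 2 2,3-epoxycyclohexanone (7-oxabicyclo[4.1.0]heptan-2-one, cis-fused, racemic)
Conditions: 30% aq. H2O2 (1.3 equiv), NaOH (0.2 equiv), MeOH, 0–10 °C
Reagents that add atoms: hydrogen peroxide, OO
Why: Weitz–Scheffer nucleophilic epoxidation, in which hydroperoxide anion adds to the β-carbon of the enone and the enolate closes onto the O–O bond, the cis fusion being enforced by the bicycle and the racemic nature of 2 being irrelevant because both centres are destroyed later.

Step 2
Reactants: 2 2,3-epoxycyclohexanone (1.2 equiv); 3 2,4-dibromophenol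
Product: 5 2-(2,4-dibromophenoxy)cyclohex-2-en-1-one, via hydroxy ketone 4 (not isolated)
Conditions: KH (0.2 equiv), THF–DMPU (4:1), reflux
Reagents that add atoms: none
Why: Base-catalysed opening of an α,β-epoxy ketone by a phenoxide followed by dehydration, a standard entry to 2-aryloxycyclohex-2-enones: the phenoxide attacks the carbonyl-activated α-carbon C2 in an SN2 process with inversion (trans-4), further 3 protonates the alkoxide, and E1cB loss of water (acidic C2–H, β-hydroxyl at C3) gives the conjugated enol ether and returns the base, so that the crowded C2–O bond is made at an sp3 carbon before its C3 bromine neighbour exists.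

Step 3
Reactants: 5 2-(2,4-dibromophenoxy)cyclohex-2-en-1-one; 6 bromine (3.0 equiv in all)
Product: 12 3,6-dibromo-2-(2,4-dibromophenoxy)phenol, via 6-bromoenone 7 (not isolated), via 6,6-dibromoenone 8 (not isolated), via tetrabromo ketone 9 (not isolated), via 3,6,6-tribromoenone 10 (not isolated), via cross-conjugated dienone 11 (not isolated)
Conditions: LiN(SiMe3)2 (1.0 equiv) then Br2 (1.0 equiv), THF, −78 °C, run twice in the same flask; evaporate THF and HN(SiMe3)2 (≤20 °C); Br2 (1.0 equiv), CH2Cl2, dark, −20 → 0 °C until colourless; DBU (3.2 equiv), 0 °C → rt; 1 M HCl work-up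
Reagents that add atoms: bromine (compound 6), BrBr
Why: LiN(SiMe3)2 deprotonates 5 kinetically at C6, the only α-CH2 of the C1 carbonyl, Br2 traps the cross-conjugated enolate as 7, and because the remaining C6–H of 7 is now the most acidic proton the second cycle puts the second bromine on the same carbon (8); strong-base control is chosen because acid-catalysed enolization of an enone also runs vinylogously toward C4. Once the silylamine has been stripped off, the third Br2 adds anti across the C2=C3 aryl enol ether with electrophilic bromine on the oxygen-activated β-carbon C3 (9), while the carbonyl of 8, flanked by CBr2 and without α-hydrogen, is too weakly basic to enolize toward C4. DBU then expels the labile tertiary α-bromo ether bromide at C2 together with its only neighbouring hydrogen, C3–H, to restore the enone as 10, removes HBr across C5–C6 in an E2 step, and dienone 11, whose C4 is still a CH2 group, tautomerizes irreversibly to the phenolate of 12. The closest known reaction types are the position-specific bromination of kinetic lithium enolates, the bromination–dehydrobromination of cyclic enol ethers to β-bromo enol ethers and the base-induced aromatization of α,α-dibromo ketones, as in 2,2-dibromo-1-tetralone to 2-bromo-1-naphthol. No ring closes and no stereocentre is kept, since the racemic centres of 7 and 9 are erased on aromatization. The selectivity needed is C3 and C6 over C4 and ring B: enolate and enol ether polarity secure the first, the two deactivating bromines and the enone-shared oxygen lone pair protect ring B, and C4 stays free because ring A becomes a phenol only after all Br2 has been consumed.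

Compound list
1 | cyclohex-2-en-1-one | O=C1C=CCCC1 | starting material
2 | 2,3-epoxycyclohexanone (7-oxabicyclo[4.1.0]heptan-2-one), cis-fused, racemic | O=C1CCC[C@H]2O[C@@H]12 | intermediate
3 | 2,4-dibromophenol | Oc1ccc(Br)cc1Br | starting material
4 | trans-2-(2,4-dibromophenoxy)-3-hydroxycyclohexan-1-one, racemic, not isolated | O=C1CCC[C@@H](O)[C@@H]1Oc1ccc(Br)cc1Br | intermediate
5 | 2-(2,4-dibromophenoxy)cyclohex-2-en-1-one | O=C1CCCC=C1Oc1ccc(Br)cc1Br | intermediate
6 | bromine | BrBr | starting material
7 | 6-bromo-2-(2,4-dibromophenoxy)cyclohex-2-en-1-one, racemic, not isolated | O=C1C(Br)CCC=C1Oc1ccc(Br)cc1Br | intermediate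
8 | 6,6-dibromo-2-(2,4-dibromophenoxy)cyclohex-2-en-1-one, not isolated | O=C1C(Oc2ccc(Br)cc2Br)=CCCC1(Br)Br | intermediate
9 | 2,3,6,6-tetrabromo-2-(2,4-dibromophenoxy)cyclohexan-1-one, C2 and C3 bromines trans (anti addition), racemic, not isolated | O=C1C(Br)(Br)CC[C@H](Br)[C@]1(Br)Oc1ccc(Br)cc1Br | intermediate
10 | 3,6,6-tribromo-2-(2,4-dibromophenoxy)cyclohex-2-en-1-one, not isolated | O=C1C(Oc2ccc(Br)cc2Br)=C(Br)CCC1(Br)Br | intermediate
11 | 3,6-dibromo-2-(2,4-dibromophenoxy)cyclohexa-2,5-dien-1-one, not isolated | O=C1C(Br)=CCC(Br)=C1Oc1ccc(Br)cc1Br | intermediate
12 | 3,6-dibromo-2-(2,4-dibromophenoxy)phenol | Oc1c(Br)ccc(Br)c1Oc1ccc(Br)cc1Br | target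

Total step count: 3
Longest linear sequence: 3 steps (1 → 2 → 5 → 12)

Steps most likely to fail

**Step 3 (key step).** Site control may erode after the enolate stage.
- Elimination from the Br2 adduct toward C4, or halophilic attack of bromide or DBU on the C2 bromine, would strip the C3 bromine again.
- Transfer of positive bromine from the gem-dibromide to the emerging phenolate would brominate C4.

In the fallback, ring A is bought aromatic with both bromines in place and its oxygen is introduced last. It sets out from 3. An SNAr reaction joins 3 to commercial 3,6-dibromo-2-fluorobenzaldehyde (O=Cc1c(F)c(Br)ccc1Br; K2CO3, DMF, 90 °C), whose fluorine is activated by the ortho formyl group. This gives 3,6-dibromo-2-(2,4-dibromophenoxy)benzaldehyde F1. Baeyer–Villiger oxidation with mCPBA (CH2Cl2, reflux), with migration of the aryl group that carries the ortho aryloxy donor, should give 3,6-dibromo-2-(2,4-dibromophenoxy)phenyl formate F2. Cleavage of the formate with aq. NaOH in MeOH and acidification comes back to the route at 12.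

**Step 2.** The weakly nucleophilic, ortho-substituted phenoxide may attack slowly. Base-induced self-condensation of the epoxy ketone, opening by the water formed, or stalling before dehydration could then take over.

The fallback makes the ether at a saturated α-halo ketone and introduces the double bond afterwards. It sets out from 3, which is O-alkylated with commercial 2-chlorocyclohexanone (O=C1CCCCC1Cl; K2CO3, cat. KI, acetone, reflux) to give 2-(2,4-dibromophenoxy)cyclohexan-1-one F3. Soft enolization with TMSOTf and Et3N (CH2Cl2, 0 °C → rt) toward the more acidic, aryloxy-bearing C2–H gives [2-(2,4-dibromophenoxy)cyclohex-1-en-1-yl]oxytrimethylsilane F4. NBS (THF, −78 → 0 °C) converts this into 2-bromo-2-(2,4-dibromophenoxy)cyclohexan-1-one F5. This tertiary α-bromo ether can lose HBr only toward C3 (Et3N, same flask), which comes back to the route at 5.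

**Step 1.** The small, volatile and water-soluble product may be lost during aqueous work-up, and alkaline peroxide or hydroxide may attack the epoxy ketone further.

The fallback epoxidizes at the alcohol oxidation level and restores the ketone under non-aqueous, non-basic conditions. It sets out from 1. Luche reduction (NaBH4, CeCl3·7H2O, MeOH, 0 °C) gives cyclohex-2-en-1-ol F6. Hydroxyl-directed epoxidation with mCPBA (CH2Cl2, 0 °C) gives cis-2,3-epoxycyclohexan-1-ol F7. Oxidation with Dess–Martin periodinane (NaHCO3, CH2Cl2, rt) comes back to the route at 2.

Further compounds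
F1 | step 3 | 3,6-dibromo-2-(2,4-dibromophenoxy)benzaldehyde | O=Cc1c(Br)ccc(Br)c1Oc1ccc(Br)cc1Br
F2 | step 3 | 3,6-dibromo-2-(2,4-dibromophenoxy)phenyl formate | O=COc1c(Br)ccc(Br)c1Oc1ccc(Br)cc1Br
F3 | step 2 | 2-(2,4-dibromophenoxy)cyclohexan-1-one, racemic | O=C1CCCCC1Oc1ccc(Br)cc1Br
F4 | step 2 | [2-(2,4-dibromophenoxy)cyclohex-1-en-1-yl]oxytrimethylsilane | C[Si](C)(C)OC1=C(Oc2ccc(Br)cc2Br)CCCC1
F5 | step 2 | 2-bromo-2-(2,4-dibromophenoxy)cyclohexan-1-one, racemic | O=C1CCCCC1(Br)Oc1ccc(Br)cc1Br
F6 | step 1 | cyclohex-2-en-1-ol, racemic | OC1C=CCCC1
F7 | step 1 | cis-2,3-epoxycyclohexan-1-ol, racemic | O[C@H]1CCC[C@H]2O[C@@H]12
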